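Ring B of the target (C9a, C4a, C10, C11, C12, C9) is treated as a latent 4,4-disubstituted cyclohexa-2,5-dienone: C11 is its carbonyl carbon, C9a its prochiral quaternary carbon, and the ring A ketone carbon C4 sits on C4a, β to C11. An enantioselective intramolecular Stetter reaction of an aldehyde tethered through ketal-masked C1 therefore forms C4–C4a, closes ring A, fixes C9a and leaves the second enone for arylation at C9. The precursor, 4-prenyl-4-[2-(3-oxopropyl)-1,3-dioxolan-2-yl]cyclohexa-2,5-dienone, comes from benzoic acid by Birch prenylation. Afterwards C4a is flattened, the arene is added anti to prenyl and closed onto C4a with capture of the C10=C11 enolate.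

Key step: step 8

Remark: atom labels are those of the target (ring A: C9a, C1–C4, C4a; ring B: C9a, C4a, C10, C11, C12, C9; arene: C4b, C5–C8, C8a). The sense of induction of the aminoindanol triazolium catalyst is assumed by analogy with oxygen-tethered dienones; should a test run show the opposite sense, the antipodal catalyst (from the other enantiomer of cis-1-amino-2-indanol) is used.

Step 1
Reactants: 1 benzoic acid; 2 prenyl bromide (1-bromo-3-methylbut-2-ene)
Product: 3 1-(3-methylbut-2-en-1-yl)cyclohexa-2,5-diene-1-carboxylic acid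
Conditions: Li, NH3(l), THF, −78 °C; then 2; aq. HCl work-up
Reagents that add atoms: none
Why: Birch reductive alkylation, in which the dissolving metal turns benzoate into the 1,4-dihydro dianion and the allylic bromide alkylates the carboxyl-bearing carbon; no stereocenter is formed.

Step 2
Reactants: 3 1-(3-methylbut-2-en-1-yl)cyclohexa-2,5-diene-1-carboxylic acid
Product: 5 N-methoxy-N-methyl-1-(3-methylbut-2-en-1-yl)cyclohexa-2,5-diene-1-carboxamide, via acid chloride 4 (not isolated)
Conditions: (COCl)2, DMF (cat.), CH2Cl2, 0 → 23 °C; then MeNH(OMe)·HCl, Et3N, CH2Cl2, 0 °C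
Reagents that add atoms: N,O-dimethylhydroxylamine hydrochloride, CNOC.Cl
Why: acyl chloride formation followed by amidation (Weinreb amide synthesis) copes with the quaternary α-carbon and spares the skipped diene at low temperature.

Step 3
Reactants: 5 N-methoxy-N-methyl-1-(3-methylbut-2-en-1-yl)cyclohexa-2,5-diene-1-carboxamide; 6 (3-bromopropoxy)(tert-butyl)dimethylsilane
Product: 8 4-(tert-butyldimethylsilyloxy)-1-[1-(3-methylbut-2-en-1-yl)cyclohexa-2,5-dien-1-yl]butan-1-one, via Grignard reagent 7 (not isolated)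
Conditions: 6, Mg, THF, 40 °C; then 5, 0 → 23 °C; cold 1 M HCl work-up
Reagents that add atoms: none
Why: Weinreb ketone synthesis, in which the chelated tetrahedral adduct stops at the ketone stage even with a neopentylic amide, so the whole C1–C4 tether arrives in one step with C4 already oxygenated.

Step 4
Reactants: 8 4-(tert-butyldimethylsilyloxy)-1-[1-(3-methylbut-2-en-1-yl)cyclohexa-2,5-dien-1-yl]butan-1-one
Product: 9 tert-butyldimethyl(3-{2-[1-(3-methylbut-2-en-1-yl)cyclohexa-2,5-dien-1-yl]-1,3-dioxolan-2-yl}propoxy)silane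
Conditions: Me3SiOCH2CH2OSiMe3, Me3SiOTf (cat.), CH2Cl2, −78 → −20 °C; pyridine quench
Reagents that add atoms: 1,2-bis(trimethylsilyloxy)ethane, C[Si](C)(C)OCCO[Si](C)(C)C
Why: silyl-triflate-catalysed dioxolanation with the bis-silyl ether is aprotic and driven by siloxane formation, which suits a hindered ketone beside an acid-sensitive skipped diene; the ketal keeps C1 achiral and blocks later loss of the acyl group.

Step 5
Reactants: 9 tert-butyldimethyl(3-{2-[1-(3-methylbut-2-en-1-yl)cyclohexa-2,5-dien-1-yl]-1,3-dioxolan-2-yl}propoxy)silane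
Product: 10 4-{2-[3-(tert-butyldimethylsilyloxy)propyl]-1,3-dioxolan-2-yl}-4-(3-methylbut-2-en-1-yl)cyclohexa-2,5-dien-1-one
Conditions: (C5H5NH)2Cr2O7, t-BuOOH, Celite, PhH, 23 °C
Reagents that add atoms: tert-butyl hydroperoxide, CC(C)(C)OO
Why: chromium-mediated allylic oxidation, with the hydroperoxide as terminal oxidant, attacks the doubly allylic ring CH2 much faster than the prenyl allylic positions and gives the cross-conjugated dienone, the usual outcome for Birch alkylation products.

Step 6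
Reactants: 10 4-{2-[3-(tert-butyldimethylsilyloxy)propyl]-1,3-dioxolan-2-yl}-4-(3-methylbut-2-en-1-yl)cyclohexa-2,5-dien-1-one
Product: 11 4-[2-(3-hydroxypropyl)-1,3-dioxolan-2-yl]-4-(3-methylbut-2-en-1-yl)cyclohexa-2,5-dien-1-one
Conditions: Bu4NF, AcOH, THF, 0 → 23 °C
Reagents that add atoms: none
Why: buffered fluoride desilylation frees the primary alcohol without touching the dienone or the ketal.

Step 7
Reactants: 11 4-[2-(3-hydroxypropyl)-1,3-dioxolan-2-yl]-4-(3-methylbut-2-en-1-yl)cyclohexa-2,5-dien-1-one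
Product: 12 3-{2-[1-(3-methylbut-2-en-1-yl)-4-oxocyclohexa-2,5-dien-1-yl]-1,3-dioxolan-2-yl}propanal
Conditions: Dess–Martin periodinane, pyridine, CH2Cl2, 0 → 23 °C
Reagents that add atoms: none
Why: Dess–Martin oxidation gives the aldehyde under near-neutral conditions only after the radical oxidation of step 5 is over; 12 is used at once.

Step 8
Reactants: 12 3-{2-[1-(3-methylbut-2-en-1-yl)-4-oxocyclohexa-2,5-dien-1-yl]-1,3-dioxolan-2-yl}propanal
Product: 13 (4aR,8aS)-1,1-ethylenedioxy-8a-(3-methylbut-2-en-1-yl)-1,2,3,4a,5,8a-hexahydronaphthalene-4,6-dione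
Conditions: chiral 2-(pentafluorophenyl)-5a,10b-dihydro-4H,6H-indeno[2,1-b][1,2,4]triazolo[4,3-d][1,4]oxazin-2-ium tetrafluoroborate (20 mol%), KN(SiMe3)2 (20 mol%), PhMe, 23 °C
Reagents that add atoms: none
Why: The carbene adds to the aldehyde and proton transfer gives the Breslow intermediate, whose nucleophilic C4 adds to the dienone β-carbon C4a; protonation at C10 and release of the carbene give the 1,4-diketone. The closest known reaction type is the asymmetric intramolecular Stetter desymmetrisation of 4,4-disubstituted cyclohexadienones with aminoindanol triazolium salts, extended here to an all-carbon tether. Ring A closes 6-exo-trig, helped by the fully substituted ketal carbon C1 in the tether. C9a is set by the catalyst, which selects one of the two enantiotopic olefins, and C4a follows from delivery of C4 on the face that carries the tether, hence the cis fusion. The step needs group selectivity and conjugate addition in preference to aldol or benzoin pathways: the symmetric C1 ketal makes the two olefins strictly enantiotopic and removes the 4-acyl group that could be expelled with aromatisation, and the non-enolisable dienone offers only its β-carbons.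

Step 9
Reactants: 13 (4aR,8aS)-1,1-ethylenedioxy-8a-(3-methylbut-2-en-1-yl)-1,2,3,4a,5,8a-hexahydronaphthalene-4,6-dione
Product: 14 (4aR,8aS)-1,1:4,4-bis(ethylenedioxy)-8a-(3-methylbut-2-en-1-yl)-1,2,3,4,4a,8a-hexahydronaphthalen-6(5H)-one
Conditions: Me3SiOCH2CH2OSiMe3, Me3SiOTf (cat.), CH2Cl2, −78 → −40 °C
Reagents that add atoms: 1,2-bis(trimethylsilyloxy)ethane, C[Si](C)(C)OCCO[Si](C)(C)C
Why: chemoselective ketalisation, since the saturated C4 ketone reacts at low temperature while the conjugated C11 carbonyl does not; this leaves C11 as the only carbonyl group for steps 10 and 11, and any epimerisation at C4a is of no consequence.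

Step 10
Reactants: 14 (4aR,8aS)-1,1:4,4-bis(ethylenedioxy)-8a-(3-methylbut-2-en-1-yl)-1,2,3,4,4a,8a-hexahydronaphthalen-6(5H)-one
Product: 16 (8aS)-1,1:4,4-bis(ethylenedioxy)-8a-(3-methylbut-2-en-1-yl)-1,2,3,4-tetrahydronaphthalen-6(8aH)-one, via silyl dienol ether 15 (not isolated)
Conditions: LiN(i-Pr)2, Me3SiCl, THF, −78 °C; then Pd(OAc)2, MeCN, 23 °C
Reagents that add atoms: none
Why: Saegusa–Ito oxidation, in which kinetic deprotonation can only occur at C10 and the palladium enolate loses the C4a hydrogen; this erases the C4a stereocenter and flattens the ring fusion before the aryl group is introduced.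

Step 11
Reactants: 16 (8aS)-1,1:4,4-bis(ethylenedioxy)-8a-(3-methylbut-2-en-1-yl)-1,2,3,4-tetrahydronaphthalen-6(8aH)-one; 17 2-bromo-1,4-dimethoxybenzene
Product: 20 (8R,8aS)-8-(2,5-dimethoxyphenyl)-1,1:4,4-bis(ethylenedioxy)-8a-(3-methylbut-2-en-1-yl)-1,2,3,4,8,8a-hexahydronaphthalen-6(7H)-one, via aryl Grignard reagent 18 (not isolated), via silyl dienol ether 19 (not isolated)
Conditions: 17, Mg, THF, 50 °C; then 16, CuBr·SMe2 (10 mol%), Me3SiCl, THF, −78 → −30 °C; cold 1 M HCl work-up
Reagents that add atoms: none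
Why: copper-catalysed conjugate addition of the aryl Grignard reagent, accelerated by Me3SiCl, goes to the unsubstituted β-carbon C9 and not to the fully substituted C4a; with C4a planar the prenyl group is pseudo-axial on ring B, so axial attack anti to it sets C9, just as nucleophiles enter C1 of steroidal 1,4-dien-3-ones anti to the angular methyl group.

Step 12
Reactants: 20 (8R,8aS)-8-(2,5-dimethoxyphenyl)-1,1:4,4-bis(ethylenedioxy)-8a-(3-methylbut-2-en-1-yl)-1,2,3,4,8,8a-hexahydronaphthalen-6(7H)-one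
Product: 21 (8R,8aS)-8-(2,5-dimethoxyphenyl)-8a-(3-methylbut-2-en-1-yl)-2,3,8,8a-tetrahydronaphthalene-1,4,6(7H)-trione
Conditions: 2 M HCl, THF, 23 °C
Reagents that add atoms: water, O
Why: acid hydrolysis of both dioxolanes unveils C1 and C4 and turns C4a=C10 into an ene-dione; ring B is no longer a dienone, so the free C1 acyl group cannot be expelled, and dilute aqueous acid is too weak to start the arene cyclisation.

Step 13
Reactants: 21 (8R,8aS)-8-(2,5-dimethoxyphenyl)-8a-(3-methylbut-2-en-1-yl)-2,3,8,8a-tetrahydronaphthalene-1,4,6(7H)-trione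
Product: 23 (4aR,9R,9aS)-5,8-dimethoxy-9a-(3-methylbut-2-en-1-yl)-1,4-dioxo-2,3,9,9a-tetrahydro-4a,9-prop[1]enofluoren-11-yl trifluoromethanesulfonate, via bridged enol silane 22 (not isolated)
Conditions: t-BuMe2SiOTf, 2,6-di-tert-butyl-4-methylpyridine, CH2Cl2, −78 → −40 °C; then PhNTf2, CsF, DME, 23 °C
Reagents that add atoms: N-phenylbis(trifluoromethanesulfonimide), O=S(=O)(N(c1ccccc1)S(=O)(=O)C(F)(F)F)C(F)(F)F
Why: Friedel–Crafts conjugate addition under silyl triflate activation (Mukaiyama–Michael type), in which the axial C9 aryl ring attacks C4a through C4b (ortho to the C5 methoxy group, 5-exo-trig) on the face it occupies and so sets the quaternary C4a, while silyl transfer fixes the enol at C10=C11; fluoride-triggered triflation keeps that regiochemistry, which later enolisation of the bridged ketone would be expected to place on the C12 side.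

Step 14
Reactants: 23 (4aR,9R,9aS)-5,8-dimethoxy-9a-(3-methylbut-2-en-1-yl)-1,4-dioxo-2,3,9,9a-tetrahydro-4a,9-prop[1]enofluoren-11-yl trifluoromethanesulfonate
Product: 24 (4aR,9R,9aS)-5,8-dimethoxy-11-methyl-9a-(3-methylbut-2-en-1-yl)-2,3,9,9a-tetrahydro-4a,9-prop[1]enofluorene-1,4-dione
Conditions: MeZnCl, Pd(PPh3)4 (5 mol%), THF, 23 → 50 °C
Reagents that add atoms: methylzinc chloride, C[Zn]Cl
Why: Negishi coupling of the enol triflate installs the C11 methyl group with the olefin fixed at C10=C11, and organozinc halides leave the ring A ketones alone.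

Step 15
Reactants: 24 (4aR,9R,9aS)-5,8-dimethoxy-11-methyl-9a-(3-methylbut-2-en-1-yl)-2,3,9,9a-tetrahydro-4a,9-prop[1]enofluorene-1,4-dione
Product: 25 (4aR,9R,9aS)-5,8-dimethoxy-11-methyl-9a-(3-methylbut-2-en-1-yl)-9,9a-dihydro-4a,9-prop[1]enofluorene-1,4-dione
Conditions: IBX, DMSO/PhF, 65 °C
Reagents that add atoms: none
Why: IBX dehydrogenation of the cyclohexane-1,4-dione can only give the C2=C3 ene-dione, because C4a and C9a are quaternary.

Step 16
Reactants: 25 (4aR,9R,9aS)-5,8-dimethoxy-11-methyl-9a-(3-methylbut-2-en-1-yl)-9,9a-dihydro-4a,9-prop[1]enofluorene-1,4-dione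
Product: 27 (4aR,9R,9aS)-5,8-dihydroxy-11-methyl-9a-(3-methylbut-2-en-1-yl)-9,9a-dihydro-4a,9-prop[1]enofluorene-1,4-dione, via quinone 26 (not isolated)
Conditions: (NH4)2Ce(NO3)6, MeCN/H2O, 0 °C; then aq. Na2S2O4, EtOAc, 23 °C
Reagents that add atoms: water, O
Why: oxidative demethylation of the 1,4-dimethoxyarene to the quinone (oxygen from water) tolerates the olefins and the ene-dione, and the dithionite wash should reduce only the benzoquinone, so neither acid nor Lewis acid touches the prenyl group.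

Compound list

1 | benzoic acid | OC(=O)c1ccccc1 | starting material
2 | prenyl bromide (1-bromo-3-methylbut-2-ene) | CC(C)=CCBr | starting material
3 | 1-(3-methylbut-2-en-1-yl)cyclohexa-2,5-diene-1-carboxylic acid | CC(C)=CCC1(C(=O)O)C=CCC=C1 | intermediate
4 | 1-(3-methylbut-2-en-1-yl)cyclohexa-2,5-diene-1-carbonyl chloride | CC(C)=CCC1(C(=O)Cl)C=CCC=C1 | intermediate (not isolated)
5 | N-methoxy-N-methyl-1-(3-methylbut-2-en-1-yl)cyclohexa-2,5-diene-1-carboxamide | CC(C)=CCC1(C(=O)N(C)OC)C=CCC=C1 | intermediate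
6 | (3-bromopropoxy)(tert-butyl)dimethylsilane | BrCCCO[Si](C)(C)C(C)(C)C | starting material
7 | [3-(tert-butyldimethylsilyloxy)propyl]magnesium bromide | Br[Mg]CCCO[Si](C)(C)C(C)(C)C | intermediate (not isolated)
8 | 4-(tert-butyldimethylsilyloxy)-1-[1-(3-methylbut-2-en-1-yl)cyclohexa-2,5-dien-1-yl]butan-1-one | CC(C)=CCC1(C(=O)CCCO[Si](C)(C)C(C)(C)C)C=CCC=C1 | intermediate
9 | tert-butyldimethyl(3-{2-[1-(3-methylbut-2-en-1-yl)cyclohexa-2,5-dien-1-yl]-1,3-dioxolan-2-yl}propoxy)silane | CC(C)=CCC1(C=CCC=C1)C1(CCCO[Si](C)(C)C(C)(C)C)OCCO1 | intermediate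
10 | 4-{2-[3-(tert-butyldimethylsilyloxy)propyl]-1,3-dioxolan-2-yl}-4-(3-methylbut-2-en-1-yl)cyclohexa-2,5-dien-1-one | CC(C)=CCC1(C=CC(=O)C=C1)C1(CCCO[Si](C)(C)C(C)(C)C)OCCO1 | intermediate
11 | 4-[2-(3-hydroxypropyl)-1,3-dioxolan-2-yl]-4-(3-methylbut-2-en-1-yl)cyclohexa-2,5-dien-1-one | CC(C)=CCC1(C=CC(=O)C=C1)C1(CCCO)OCCO1 | intermediate
12 | 3-{2-[1-(3-methylbut-2-en-1-yl)-4-oxocyclohexa-2,5-dien-1-yl]-1,3-dioxolan-2-yl}propanal (precursor of the key step) | CC(C)=CCC1(C=CC(=O)C=C1)C1(CCC=O)OCCO1 | intermediate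
13 | (4aR,8aS)-1,1-ethylenedioxy-8a-(3-methylbut-2-en-1-yl)-1,2,3,4a,5,8a-hexahydronaphthalene-4,6-dione; cis-fused, C4a–H and prenyl on the same face (product of the key step) | CC(C)=CC[C@@]12C3(OCCO3)CCC(=O)[C@@H]1CC(=O)C=C2 | intermediate
14 | (4aR,8aS)-1,1:4,4-bis(ethylenedioxy)-8a-(3-methylbut-2-en-1-yl)-1,2,3,4,4a,8a-hexahydronaphthalen-6(5H)-one; cis-fused | CC(C)=CC[C@@]12C3(OCCO3)CCC4(OCCO4)[C@@H]1CC(=O)C=C2 | intermediate
15 | (4aR,8aS)-1,1:4,4-bis(ethylenedioxy)-8a-(3-methylbut-2-en-1-yl)-6-(trimethylsilyloxy)-1,2,3,4,4a,8a-hexahydronaphthalene (5,7-diene) | CC(C)=CC[C@@]12C3(OCCO3)CCC4(OCCO4)[C@@H]1C=C(O[Si](C)(C)C)C=C2 | intermediate (not isolated)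
16 | (8aS)-1,1:4,4-bis(ethylenedioxy)-8a-(3-methylbut-2-en-1-yl)-1,2,3,4-tetrahydronaphthalen-6(8aH)-one (cross-conjugated dienone) | CC(C)=CC[C@@]12C3(OCCO3)CCC4(OCCO4)C1=CC(=O)C=C2 | intermediate
17 | 2-bromo-1,4-dimethoxybenzene | COc1ccc(OC)c(Br)c1 | starting material
18 | (2,5-dimethoxyphenyl)magnesium bromide | COc1ccc(OC)c([Mg]Br)c1 | intermediate (not isolated)
19 | (8R,8aS)-8-(2,5-dimethoxyphenyl)-1,1:4,4-bis(ethylenedioxy)-8a-(3-methylbut-2-en-1-yl)-6-(trimethylsilyloxy)-1,2,3,4,8,8a-hexahydronaphthalene (4a,6-diene); aryl trans to prenyl | CC(C)=CC[C@@]12C3(OCCO3)CCC4(OCCO4)C1=CC(O[Si](C)(C)C)=C[C@@H]2c1cc(OC)ccc1OC | intermediate (not isolated)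
20 | (8R,8aS)-8-(2,5-dimethoxyphenyl)-1,1:4,4-bis(ethylenedioxy)-8a-(3-methylbut-2-en-1-yl)-1,2,3,4,8,8a-hexahydronaphthalen-6(7H)-one; aryl trans to prenyl | CC(C)=CC[C@@]12C3(OCCO3)CCC4(OCCO4)C1=CC(=O)C[C@@H]2c1cc(OC)ccc1OC | intermediate
21 | (8R,8aS)-8-(2,5-dimethoxyphenyl)-8a-(3-methylbut-2-en-1-yl)-2,3,8,8a-tetrahydronaphthalene-1,4,6(7H)-trione | CC(C)=CC[C@@]12C(=O)CCC(=O)C1=CC(=O)C[C@@H]2c1cc(OC)ccc1OC | intermediate
22 | (4aR,9R,9aS)-11-(tert-butyldimethylsilyloxy)-5,8-dimethoxy-9a-(3-methylbut-2-en-1-yl)-2,3,9,9a-tetrahydro-4a,9-prop[1]enofluorene-1,4-dione; benzo bridge anti to prenyl | CC(C)=CC[C@@]12C(=O)CCC(=O)[C@@]13C=C(O[Si](C)(C)C(C)(C)C)C[C@@H]2c1c(OC)ccc(OC)c13 | intermediate (not isolated)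
23 | (4aR,9R,9aS)-5,8-dimethoxy-9a-(3-methylbut-2-en-1-yl)-1,4-dioxo-2,3,9,9a-tetrahydro-4a,9-prop[1]enofluoren-11-yl trifluoromethanesulfonate | CC(C)=CC[C@@]12C(=O)CCC(=O)[C@@]13C=C(OS(=O)(=O)C(F)(F)F)C[C@@H]2c1c(OC)ccc(OC)c13 | intermediate
24 | (4aR,9R,9aS)-5,8-dimethoxy-11-methyl-9a-(3-methylbut-2-en-1-yl)-2,3,9,9a-tetrahydro-4a,9-prop[1]enofluorene-1,4-dione | CC(C)=CC[C@@]12C(=O)CCC(=O)[C@@]13C=C(C)C[C@@H]2c1c(OC)ccc(OC)c13 | intermediate
25 | (4aR,9R,9aS)-5,8-dimethoxy-11-methyl-9a-(3-methylbut-2-en-1-yl)-9,9a-dihydro-4a,9-prop[1]enofluorene-1,4-dione | CC(C)=CC[C@@]12C(=O)C=CC(=O)[C@@]13C=C(C)C[C@@H]2c1c(OC)ccc(OC)c13 | intermediate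
26 | (4aS,9R,9aS)-11-methyl-9a-(3-methylbut-2-en-1-yl)-9,9a-dihydro-4a,9-prop[1]enofluorene-1,4,5,8-tetrone (same spatial arrangement as 25; the C4a descriptor changes with the priorities) | CC(C)=CC[C@@]12C(=O)C=CC(=O)[C@@]13C=C(C)C[C@@H]2C=1C(=O)C=CC(=O)C13 | intermediate (not isolated)
27 | (4aR,9R,9aS)-5,8-dihydroxy-11-methyl-9a-(3-methylbut-2-en-1-yl)-9,9a-dihydro-4a,9-prop[1]enofluorene-1,4-dione (CNP0513322.1) | CC(C)=CC[C@@]12C(=O)C=CC(=O)[C@@]13C=C(C)C[C@@H]2c1c(O)ccc(O)c13 | target

Total step count: 16. Longest linear sequence: 16 steps (1 → 27); 2, 6 and 17 enter as bought reagents.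

Steps most likely to fail

Step 13. The arene may be diverted to the activated C1 carbonyl, or the prenyl olefin may add to C10 of the activated ene-dione. The enol silane may also be lost by protodesilylation or by proton exchange with the acidic ring A protons before triflation, which would move the olefin to the C12 side. The fallback reverses the polarity of the ring closure and fixes the olefin position first. Setting out from 20, dissolving-metal reduction of the enone (Li, NH3, THF, t-BuOH 1 equiv, −78 °C) and trapping of the regiodefined C10=C11 lithium enolate with PhNTf2 would give the enol triflate F1, with C4a–H trans to prenyl. Negishi methylation (MeZnCl, Pd(PPh3)4) would give the methyl olefin F2, and 2 M HCl in THF would release the dione F3. Oxidation with (NH4)2Ce(NO3)6 would give the quinone F4. With Et3N in THF the dienolate of its C4 ketone should add through its α-carbon C4a to the quinone carbon C4b and tautomerise to the hydroquinone F5; kinetic α-attack of the dienolate is relied on here, against γ-attack at C11. Excess IBX would then dehydrogenate ring A and oxidise the hydroquinone, which rejoins the route at quinone 26, and the dithionite work-up of step 16 would give 27.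

Step 8. The six-membered closure of an aliphatic Breslow intermediate may be slow, so that aldol or benzoin self-condensation of 12 competes or group selectivity erodes. The fallback uses a nitronate as the acyl anion equivalent. From alcohol 11, iodination (PPh3, I2, imidazole, CH2Cl2) would give the iodide F6, and nitrite displacement (NaNO2, DMF) the nitroalkane F7. An intramolecular nitro-Michael desymmetrisation with a cinchona-derived bifunctional thiourea (PhMe, 23 °C) would give the cis-fused nitro ketone F8 as C4 epimers. A Nef reaction (NaOMe, MeOH; then TiCl3, NH4OAc buffer) would deliver ketone 13, where the route continues.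

Step 11. Transfer of the ortho-substituted aryl group to the neopentylic C9 beside the spiroketal may be slow, with competing 1,2-addition at C11 or incomplete facial control. The fallback replaces copper by rhodium and adds reagent control. From 16, a 1,4-addition of (2,5-dimethoxyphenyl)boronic acid catalysed by monovalent rhodium ([Rh(OH)(cod)]2, a chiral diene ligand whose sense reinforces the substrate bias, KOH, dioxane/H2O, 50 °C) would give 20 directly after protonation. This makes no compound outside the list (F0).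

Further compounds
F1 | step 13 | (8R,8aS)-8-(2,5-dimethoxyphenyl)-1,1:4,4-bis(ethylenedioxy)-8a-(3-methylbut-2-en-1-yl)-1,2,3,4,4a,7,8,8a-octahydronaphthalen-6-yl trifluoromethanesulfonate, C4a–H trans to prenyl | CC(C)=CC[C@@]12C3(OCCO3)CCC4(OCCO4)[C@H]1C=C(OS(=O)(=O)C(F)(F)F)C[C@@H]2c1cc(OC)ccc1OC
F2 | step 13 | (8R,8aS)-8-(2,5-dimethoxyphenyl)-1,1:4,4-bis(ethylenedioxy)-6-methyl-8a-(3-methylbut-2-en-1-yl)-1,2,3,4,4a,7,8,8a-octahydronaphthalene | CC(C)=CC[C@@]12C3(OCCO3)CCC4(OCCO4)[C@H]1C=C(C)C[C@@H]2c1cc(OC)ccc1OC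
F3 | step 13 | (8R,8aS)-8-(2,5-dimethoxyphenyl)-6-methyl-8a-(3-methylbut-2-en-1-yl)-2,3,4a,7,8,8a-hexahydronaphthalene-1,4-dione | CC(C)=CC[C@@]12C(=O)CCC(=O)[C@H]1C=C(C)C[C@@H]2c1cc(OC)ccc1OC
F4 | step 13 | quinone of F3, with 3,6-dioxocyclohexa-1,4-dien-1-yl in place of 2,5-dimethoxyphenyl | CC(C)=CC[C@@]12C(=O)CCC(=O)[C@H]1C=C(C)C[C@@H]2C1=CC(=O)C=CC1=O
F5 | step 13 | 5,8-dihydroxy-11-methyl-9a-(3-methylbut-2-en-1-yl)-2,3,9,9a-tetrahydro-4a,9-prop[1]enofluorene-1,4-dione, configuration as in 24 | CC(C)=CC[C@@]12C(=O)CCC(=O)[C@@]13C=C(C)C[C@@H]2c1c(O)ccc(O)c13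
F6 | step 8 | 4-[2-(3-iodopropyl)-1,3-dioxolan-2-yl]-4-(3-methylbut-2-en-1-yl)cyclohexa-2,5-dien-1-one | CC(C)=CCC1(C=CC(=O)C=C1)C1(CCCI)OCCO1
F7 | step 8 | 4-(3-methylbut-2-en-1-yl)-4-[2-(3-nitropropyl)-1,3-dioxolan-2-yl]cyclohexa-2,5-dien-1-one | CC(C)=CCC1(C=CC(=O)C=C1)C1(CCC[N+](=O)[O-])OCCO1
F8 | step 8 | cis-fused 1,1-ethylenedioxy-8a-(3-methylbut-2-en-1-yl)-4-nitro-1,2,3,4,4a,8a-hexahydronaphthalen-6(5H)-one, C4 epimers, ring fusion as in 13 | CC(C)=CC[C@@]12C3(OCCO3)CCC([N+](=O)[O-])[C@@H]1CC(=O)C=C2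
F0 | step 11 | none | none
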